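## Retrosynthetic overview

1. Structural feature: in the guai-4-en-3-one core, the five-membered ring C1–C2–C3–C4–C5 holds C3=O between an unsubstituted C2H2 and C4. Its C4=C5 bond ends at the fusion atom C5 of the seven-membered ring C5–C6–C7–C8–C9–C10–C1, so C2 is a lone methylene that can be inserted between C1 and C3.
2. Late-stage disconnections: the C8 methacrylate comes from Mitsunobu inversion of the 8-epi alcohol, the C4 methyl from Negishi coupling of a 4-chloro enone, and C4=C5 from zinc-induced loss of a C5 silyloxy group.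
3. Key disconnection: removing C2 leads back to a 4,4-dichlorocyclobutanone fused at C1–C5. This is the dichloroketene (2+2) adduct of a C5=C1 silyl enol ether, with the ketene C=O carbon on C1 and the CCl2 carbon on C5.
4. The enol ether comes from two substrate-controlled conjugate additions on the seven-membered ring: isopropenyl at C7 anti to the C8 silyl ether, then methyl at C10 with Me3SiCl trapping. The starting enone, (S)-4-silyloxycyclohept-2-enone, is made from cyclohepta-1,3-diene by photooxygenation and lipase desymmetrisation.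
5. Ring order: the seven-membered ring is purchased, the four-membered ring forms in step 12, and the five-membered ring forms by 4→5 expansion in step 14.

Key step: step 14

Numbering remark: guaiane numbering is used throughout. In the monocyclic intermediates the ketone carbon is C5 and the silyloxy carbon is C8.

Assumption: the lipase is taken to acylate the R carbinol of the meso diol, as the empirical rule for lipase acylation of secondary alcohols predicts with the alkene flank as the large group. If the sense were opposite, hydrolysis of the meso diacetate with the same enzyme would give the same monoacetate.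

## Route

Step 1
Reactants: 1 cyclohepta-1,3-diene
Product: 3 (1R,4S)-cyclohept-2-ene-1,4-diol (cis meso diol), via endoperoxide 2 (not isolated)
Conditions: O2, tetraphenylporphyrin (cat.), hν (visible), CH2Cl2, 0 °C; then Zn, AcOH, 0 °C → rt
Reagents that add atoms: dioxygen, O=O
Why: Singlet-oxygen (4+2) cycloaddition puts both oxygens on one face of the diene termini, and reductive O–O cleavage by zinc in acetic acid keeps that cis relationship, so a meso diol should result.

Step 2
Reactants: 3 (1R,4S)-cyclohept-2-ene-1,4-diol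
Product: 4 (1R,4S)-4-hydroxycyclohept-2-en-1-yl acetate
Conditions: vinyl acetate, immobilised Candida antarctica lipase B, MTBE, rt
Reagents that add atoms: vinyl acetate, C=COC(C)=O
Why: In this enzymatic desymmetrisation by irreversible transesterification the lipase acylates the R carbinol and leaves the S carbinol (the later C8) free, and any over-acylation consumes mainly the minor enantiomer.

Step 3
Reactants: 4 (1R,4S)-4-hydroxycyclohept-2-en-1-yl acetate
Product: 5 (1R,4S)-4-(tert-butyldimethylsilyloxy)cyclohept-2-en-1-yl acetate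
Conditions: TBSCl, imidazole, DMF, rt
Reagents that add atoms: tert-butyldimethylsilyl chloride, CC(C)(C)[Si](C)(C)Cl
Why: Imidazole-promoted silylation of a secondary allylic alcohol touches neither stereocentre.

Step 4
Reactants: 5 (1R,4S)-4-(tert-butyldimethylsilyloxy)cyclohept-2-en-1-yl acetate
Product: 6 (1R,4S)-4-(tert-butyldimethylsilyloxy)cyclohept-2-en-1-ol
Conditions: K2CO3 (cat.), MeOH, 0 °C
Reagents that add atoms: none
Why: Carbonate-catalysed transesterification removes the acetate, and the low temperature keeps the silyl group from migrating across the ring, which would erode the enantiopurity.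

Step 5
Reactants: 6 (1R,4S)-4-(tert-butyldimethylsilyloxy)cyclohept-2-en-1-ol
Product: 7 (4S)-4-(tert-butyldimethylsilyloxy)cyclohept-2-en-1-one
Conditions: MnO2, CH2Cl2, rt
Reagents that add atoms: none
Why: Allylic alcohol oxidation on MnO2 under neutral conditions erases the R carbinol centre and leaves the enone with the single S centre at C8.

Step 6
Reactants: 7 (4S)-4-(tert-butyldimethylsilyloxy)cyclohept-2-en-1-one; 8 isopropenylmagnesium bromide
Product: 10 (3R,4S)-4-(tert-butyldimethylsilyloxy)-3-(prop-1-en-2-yl)cycloheptan-1-one, via silyl enol ether 9 (not isolated)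
Conditions: 8 (1.5 equiv), CuBr·SMe2 (20 mol %), Me3SiCl, THF, −78 °C; then 1 M aq HCl, 0 °C
Reagents that add atoms: isopropenylmagnesium bromide (8), C=C(C)[Mg]Br (Me3SiCl, C[Si](C)(C)Cl, leaves atoms only in 9)
Why: In this copper-catalysed conjugate addition accelerated by Me3SiCl the nucleophile attacks C7 on the face opposite the adjacent C8 silyloxy group, which sets C7 trans to C8, and the brief acid treatment hydrolyses the C5=C6 enol ether.

Step 7
Reactants: 10 (3R,4S)-4-(tert-butyldimethylsilyloxy)-3-(prop-1-en-2-yl)cycloheptan-1-one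
Product: 11 (3S,4S)-4-(tert-butyldimethylsilyloxy)-3-(2-hydroxypropan-2-yl)cycloheptan-1-one
Conditions: Co(acac)2 (15 mol %), PhSiH3, O2 (1 atm), THF, rt
Reagents that add atoms: dioxygen, O=O
Why: In the Mukaiyama hydration a cobalt hydride delivers a hydrogen atom to the terminal alkene carbon, O2 traps the tertiary C11 radical and the silane reduces the peroxide, which should give the Markovnikov tertiary alcohol without touching the ketone or silyl ether and creates no stereocentre.

Step 8
Reactants: 11 (3S,4S)-4-(tert-butyldimethylsilyloxy)-3-(2-hydroxypropan-2-yl)cycloheptan-1-one; 12 acetic anhydride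
Product: 13 2-[(1S,2S)-2-(tert-butyldimethylsilyloxy)-6-oxocycloheptyl]propan-2-yl acetate
Conditions: 12, DMAP, Et3N, CH2Cl2, rt → 40 °C
Reagents that add atoms: acetic anhydride (12), CC(=O)OC(C)=O
Why: DMAP-catalysed acylation through the N-acetylpyridinium ion is strong enough for the hindered tertiary C11 hydroxyl, and because that hydroxyl is γ to the ketone, retro-aldol and elimination pathways are excluded.

Step 9
Reactants: 13 2-[(1S,2S)-2-(tert-butyldimethylsilyloxy)-6-oxocycloheptyl]propan-2-yl acetate
Product: 14 2-[(1S,2S)-2-(tert-butyldimethylsilyloxy)-6-(trimethylsilyloxy)cyclohept-5-en-1-yl]propan-2-yl acetate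
Conditions: LiN(SiMe3)2 (1.1 equiv) added to 13 and Me3SiCl, THF, −78 °C
Reagents that add atoms: chlorotrimethylsilane, C[Si](C)(C)Cl
Why: In this kinetic enolisation with in situ silylation the silazide is basic enough for the ketone but hardly for the less acidic acetate, and it takes a proton from the open C1 methylene and not from C6, which the branched C7 side chain screens.

Step 10
Reactants: 14 2-[(1S,2S)-2-(tert-butyldimethylsilyloxy)-6-(trimethylsilyloxy)cyclohept-5-en-1-yl]propan-2-yl acetate
Product: 15 2-[(1S,2S)-2-(tert-butyldimethylsilyloxy)-6-oxocyclohept-4-en-1-yl]propan-2-yl acetate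
Conditions: Pd(OAc)2 (1.05 equiv), MeCN, rt
Reagents that add atoms: none
Why: In the Saegusa–Ito oxidation, palladation of the enol ether at C1 followed by syn β-hydride elimination from C10 gives the C1=C10 enone with the regiochemistry fixed in step 9.

Step 11
Reactants: 15 2-[(1S,2S)-2-(tert-butyldimethylsilyloxy)-6-oxocyclohept-4-en-1-yl]propan-2-yl acetate; 16 methylmagnesium bromide
Product: 17 2-[(1S,2S,4S)-2-(tert-butyldimethylsilyloxy)-4-methyl-6-(trimethylsilyloxy)cyclohept-5-en-1-yl]propan-2-yl acetate
Conditions: 16 (1.5 equiv), CuBr·SMe2 (10 mol %), Me3SiCl, HMPA, THF, −78 °C; Et3N, then cold aq NaHCO3/pentane work-up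
Reagents that add atoms: methylmagnesium bromide (16), C[Mg]Br; chlorotrimethylsilane, C[Si](C)(C)Cl
Why: In this copper-catalysed 1,4-addition with Me3SiCl/HMPA acceleration, axial attack at C10 of the chair-like enone that keeps the trans C7 and C8 substituents equatorial should place the methyl trans to the C8 silyl ether and cis to the C7 side chain (10S), and silylation of the enolate fixes the double bond at C5=C1.

Step 12
Reactants: 17 2-[(1S,2S,4S)-2-(tert-butyldimethylsilyloxy)-4-methyl-6-(trimethylsilyloxy)cyclohept-5-en-1-yl]propan-2-yl acetate; 18 trichloroacetyl chloride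
Product: 20 2-[(1R,3S,4S,6S,7R)-4-(tert-butyldimethylsilyloxy)-9,9-dichloro-6-methyl-8-oxo-1-(trimethylsilyloxy)bicyclo[5.2.0]nonan-3-yl]propan-2-yl acetate, via dichloroketene 19 (not isolated)
Conditions: 18 (2 equiv), Zn–Cu couple, Et2O–DME, rt
Reagents that add atoms: trichloroacetyl chloride (18), ClC(=O)C(Cl)(Cl)Cl
Why: In this ketene–alkene (2+2) cycloaddition the nucleophilic C1 bonds to the ketene carbonyl carbon (C3) and the CCl2 carbon (C4) closes on the oxygen-bearing C5, suprafacially and on the face opposite the pseudoaxial C10 methyl, which sets C1 (R) and C5 (R) in a cis-fused cyclobutanone, while DME ties up ZnCl2 so that the labile β-silyloxy ketone survives.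

Step 13
Reactants: 21 N-methyl-N-nitroso-4-methylbenzenesulfonamide
Product: 22 diazomethane (dry alcohol-free ethereal solution)
Conditions: KOH, H2O–2-(2-ethoxyethoxy)ethanol–Et2O, 65 °C, co-distillation; distillate dried over KOH pellets
Reagents that add atoms: none
Why: In this base-induced fragmentation of an N-nitrososulfonamide, hydroxide takes the sulfonyl group and the methyldiazotate loses water to give diazomethane, which distils with the ether.

Step 14
Reactants: 20 dichlorocyclobutanone fused at C1–C5 (1R,5R,7S,8S,10S in guaiane numbering); 22 diazomethane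
Product: 23 (1R,5R,7S,8S,10S)-11-acetoxy-8-(tert-butyldimethylsilyloxy)-4,4-dichloro-5-(trimethylsilyloxy)-15-norguaian-3-one (cis-fused perhydroazulen-3-one)
Conditions: 22 (2–3 equiv), Et2O, 0 °C → rt; excess quenched with AcOH
Reagents that add atoms: diazomethane (22), C=[N+]=[N-]
Why: Diazomethane adds through carbon to the strained, chlorine-activated C3 carbonyl to give a diazonium alkoxide, and as N2 leaves the C1–C3 bond shifts to the new methylene carbon, so C1–C2 and C2–C3 form in one event (Büchner–Curtius–Schlotterbeck homologation in its known regioselective form on α,α-dichlorocyclobutanones). The five-membered ring C1–C5 is therefore closed not by cyclisation but by a 1,2-shift that enlarges the four-membered ring C1–C3–C4–C5 by one atom, driven by release of cyclobutanone strain. No stereocentre is created, because C1 migrates with retention and C5 is untouched, so the cis fusion and the C1/C10 relationship of 20 pass unchanged into 23. The first selectivity needed is migration of C1 instead of C4, and the two chlorines on C4 secure it by making that carbon a poor migrating group towards the electron-poor centre. The second is single insertion, secured by the much higher reactivity of the cyclobutanone over the cyclopentanone product, a small excess of reagent and the acid quench. Alcohol-free and base-free reagent is used so that the C5–OSiMe3 group is not cleaved, since that would open the small ring by retro-aldol fragmentation.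

Step 15
Reactants: 23 4,4-dichloro-5-silyloxy hydroazulen-3-one
Product: 24 (1R,7S,8S,10S)-11-acetoxy-8-(tert-butyldimethylsilyloxy)-4-chloro-15-norguai-4-en-3-one
Conditions: Zn dust (1.5 equiv), AcOH–THF, 0 °C → rt
Reagents that add atoms: none
Why: In this reductive β-elimination zinc inserts into one C4–Cl bond and the zinc chloro-enolate expels the C5 silyloxy group (E1cB), which places the tetrasubstituted C4=C5 bond, erases C5, leaves C1 untouched and keeps one chlorine on C4 as a coupling handle.

Step 16
Reactants: 24 4-chloro enone; 25 methylzinc chloride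
Product: 26 (1R,7S,8S,10S)-11-acetoxy-8-(tert-butyldimethylsilyloxy)guai-4-en-3-one
Conditions: 25 (2 equiv), Pd(P(t-Bu)3)2 (5 mol %), THF–NMP, 50 °C
Reagents that add atoms: methylzinc chloride (25), C[Zn]Cl
Why: In the Negishi coupling the bulky electron-rich phosphine lets zerovalent palladium insert into the alkenyl C4–Cl bond, transmetallation from zinc and reductive elimination place the C4 methyl, and the non-basic organozinc leaves ketone, acetate, silyl ether and C1 alone.

Step 17
Reactants: 26 (1R,7S,8S,10S)-11-acetoxy-8-(tert-butyldimethylsilyloxy)guai-4-en-3-one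
Product: 27 (1R,7S,8S,10S)-11-acetoxy-8-hydroxyguai-4-en-3-one
Conditions: HF·pyridine, pyridine, THF, 0 °C → rt
Reagents that add atoms: none
Why: Fluoride-mediated Si–O cleavage in a buffered acidic medium is chosen over basic fluoride so that the tertiary acetate does not migrate to the freed C8 hydroxyl and C1 is not epimerised through the dienolate.

Step 18
Reactants: 27 (1R,7S,8S,10S)-11-acetoxy-8-hydroxyguai-4-en-3-one; 28 methacrylic acid
Product: 29 (1R,7S,8R,10S)-11-acetoxy-8-(methacryloyloxy)guai-4-en-3-one (CNP0318307.1)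
Conditions: 28, PPh3, DIAD, BHT (trace), toluene, 0 °C → rt
Reagents that add atoms: methacrylic acid (28), C=C(C)C(=O)O
Why: In the Mitsunobu esterification the C8 alcohol is activated as its oxyphosphonium salt and displaced by methacrylate in an SN2 process with inversion, which turns 8S into the 8R configuration cis to the C7 side chain.

## Compound list

1 | cyclohepta-1,3-diene | C1=CC=CCCC1 | starting material
2 | 6,7-dioxabicyclo[3.2.2]non-8-ene (meso endoperoxide) | O1[C@H]2C=C[C@@H](O1)CCC2 | intermediate
3 | (1R,4S)-cyclohept-2-ene-1,4-diol (cis, meso) | O[C@H]1C=C[C@@H](O)CCC1 | intermediate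
4 | (1R,4S)-4-hydroxycyclohept-2-en-1-yl acetate | CC(=O)O[C@H]1C=C[C@@H](O)CCC1 | intermediate
5 | (1R,4S)-4-(tert-butyldimethylsilyloxy)cyclohept-2-en-1-yl acetate | CC(=O)O[C@H]1C=C[C@@H](O[Si](C)(C)C(C)(C)C)CCC1 | intermediate
6 | (1R,4S)-4-(tert-butyldimethylsilyloxy)cyclohept-2-en-1-ol | O[C@H]1C=C[C@@H](O[Si](C)(C)C(C)(C)C)CCC1 | intermediate
7 | (4S)-4-(tert-butyldimethylsilyloxy)cyclohept-2-en-1-one | O=C1C=C[C@@H](O[Si](C)(C)C(C)(C)C)CCC1 | intermediate
8 | isopropenylmagnesium bromide | C=C(C)[Mg]Br | starting material
9 | (3R,4S)-4-(tert-butyldimethylsilyloxy)-3-(prop-1-en-2-yl)-1-(trimethylsilyloxy)cyclohept-1-ene (C5=C6 enol ether) | C[Si](C)(C)OC1=C[C@H](C(C)=C)[C@@H](O[Si](C)(C)C(C)(C)C)CCC1 | intermediate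
10 | (3R,4S)-4-(tert-butyldimethylsilyloxy)-3-(prop-1-en-2-yl)cycloheptan-1-one (C7/C8 trans) | O=C1C[C@H](C(C)=C)[C@@H](O[Si](C)(C)C(C)(C)C)CCC1 | intermediate
11 | (3S,4S)-4-(tert-butyldimethylsilyloxy)-3-(2-hydroxypropan-2-yl)cycloheptan-1-one | O=C1C[C@H](C(C)(C)O)[C@@H](O[Si](C)(C)C(C)(C)C)CCC1 | intermediate
12 | acetic anhydride | CC(=O)OC(C)=O | starting material
13 | 2-[(1S,2S)-2-(tert-butyldimethylsilyloxy)-6-oxocycloheptyl]propan-2-yl acetate | O=C1C[C@H](C(C)(C)OC(C)=O)[C@@H](O[Si](C)(C)C(C)(C)C)CCC1 | intermediate
14 | 2-[(1S,2S)-2-(tert-butyldimethylsilyloxy)-6-(trimethylsilyloxy)cyclohept-5-en-1-yl]propan-2-yl acetate (C5=C1 enol ether) | C[Si](C)(C)OC1=CCC[C@H](O[Si](C)(C)C(C)(C)C)[C@@H](C(C)(C)OC(C)=O)C1 | intermediate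
15 | 2-[(1S,2S)-2-(tert-butyldimethylsilyloxy)-6-oxocyclohept-4-en-1-yl]propan-2-yl acetate (C1=C10 enone) | O=C1C[C@H](C(C)(C)OC(C)=O)[C@@H](O[Si](C)(C)C(C)(C)C)CC=C1 | intermediate
16 | methylmagnesium bromide | C[Mg]Br | starting material
17 | 2-[(1S,2S,4S)-2-(tert-butyldimethylsilyloxy)-4-methyl-6-(trimethylsilyloxy)cyclohept-5-en-1-yl]propan-2-yl acetate | C[Si](C)(C)OC1=C[C@@H](C)C[C@H](O[Si](C)(C)C(C)(C)C)[C@@H](C(C)(C)OC(C)=O)C1 | intermediate
18 | trichloroacetyl chloride | ClC(=O)C(Cl)(Cl)Cl | starting material
19 | dichloroketene | ClC(Cl)=C=O | intermediate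
20 | 2-[(1R,3S,4S,6S,7R)-4-(tert-butyldimethylsilyloxy)-9,9-dichloro-6-methyl-8-oxo-1-(trimethylsilyloxy)bicyclo[5.2.0]nonan-3-yl]propan-2-yl acetate (guaiane numbering 1R,5R,7S,8S,10S) | C[Si](C)(C)O[C@]12C[C@H](C(C)(C)OC(C)=O)[C@@H](O[Si](C)(C)C(C)(C)C)C[C@H](C)[C@H]1C(=O)C2(Cl)Cl | intermediate
21 | N-methyl-N-nitroso-4-methylbenzenesulfonamide | Cc1ccc(cc1)S(=O)(=O)N(C)N=O | starting material
22 | diazomethane | C=[N+]=[N-] | intermediate
23 | (1R,5R,7S,8S,10S)-11-acetoxy-8-(tert-butyldimethylsilyloxy)-4,4-dichloro-5-(trimethylsilyloxy)-15-norguaian-3-one | C[Si](C)(C)O[C@]12C[C@H](C(C)(C)OC(C)=O)[C@@H](O[Si](C)(C)C(C)(C)C)C[C@H](C)[C@H]1CC(=O)C2(Cl)Cl | intermediate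
24 | (1R,7S,8S,10S)-11-acetoxy-8-(tert-butyldimethylsilyloxy)-4-chloro-15-norguai-4-en-3-one | CC(C)(C)[Si](C)(C)O[C@H]1C[C@H](C)[C@H]2CC(=O)C(Cl)=C2C[C@@H]1C(C)(C)OC(C)=O | intermediate
25 | methylzinc chloride | C[Zn]Cl | starting material
26 | (1R,7S,8S,10S)-11-acetoxy-8-(tert-butyldimethylsilyloxy)guai-4-en-3-one | CC(C)(C)[Si](C)(C)O[C@H]1C[C@H](C)[C@H]2CC(=O)C(C)=C2C[C@@H]1C(C)(C)OC(C)=O | intermediate
27 | (1R,7S,8S,10S)-11-acetoxy-8-hydroxyguai-4-en-3-one | O[C@H]1C[C@H](C)[C@H]2CC(=O)C(C)=C2C[C@@H]1C(C)(C)OC(C)=O | intermediate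
28 | methacrylic acid | C=C(C)C(=O)O | starting material
29 | (1R,7S,8R,10S)-11-acetoxy-8-(methacryloyloxy)guai-4-en-3-one (CNP0318307.1) | C=C(C)C(=O)O[C@@H]1C[C@H](C)[C@H]2CC(=O)C(C)=C2C[C@@H]1C(C)(C)OC(C)=O | target

## Step count and risks

Total step count: 18.
Longest linear sequence: 17 (steps 1–12 and 14–18). Step 13 is a one-step side branch.

Three steps most likely to fail:

**1. Step 14 (key step).**
- The C5 silyl group may be lost, followed by retro-aldol opening of the four-membered ring before insertion.
- A second insertion or epoxide formation may occur at the still-activated cyclopentanone carbonyl.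
- The migration preference may erode.

The fallback sets out from 17 and brings in C2, C3, C4 and the C4 methyl as one four-carbon unit. Fluoride-promoted regiospecific alkylation at C1 with 1-bromobut-2-yne (anhydrous benzyltrimethylammonium fluoride, THF, 4 Å sieves), anti to the C10 methyl, should give the butynyl ketone F1. Carbonyl-assisted hydration of the alkyne (NaAuCl4 cat., aq MeOH) should give the 1,4-diketone F2. Intramolecular aldol condensation of C4 onto C5 (KOt-Bu, t-BuOH, rt) then closes the cyclopentenone and comes back to the route at 26.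

**2. Step 18.**
- The carboxylate must enter C8 on the face that carries the C7 side chain, so substitution may be too slow.
- The activated alcohol may eliminate towards C9 or C7.
- The neighbouring acetate carbonyl may capture the oxyphosphonium centre and scramble the acyl groups.

The fallback sets out from 27 and replaces substitution by an oxidation and reduction sequence. Dess–Martin periodinane buffered with NaHCO3 (CH2Cl2, 0 °C) should give the 8-ketone F3. Reduction with LiBH(s-Bu)3 (1 equiv, THF, −78 °C, pH 7 work-up) delivers hydride from the face opposite the C7 side chain and spares the hindered tetrasubstituted enone, giving the 8R alcohol F4. Immediate acylation with methacrylic anhydride, DMAP and Et3N (CH2Cl2, 0 °C) comes back to the route at 29.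

**3. Step 9.**
- Discrimination between the C1 and C6 protons may be poor.
- The acetate may be deprotonated in competition.
- The enolate may equilibrate before silylation.

The fallback sets out from enone 7, whose only kinetically accessible enolisable position is C1, and so fixes the site of unsaturation before the side chain is present. LiN(i-Pr)2 and then S-phenyl benzenethiosulfonate (THF, −78 °C) should give the 1-phenylthio enone F5 (C1 epimers, of no consequence). Copper-mediated addition of 8 anti to the C8 silyl ether gives the isopropenyl sulfide F6. Mukaiyama hydration gives the hydroxy sulfide F7, and DMAP-catalysed acetylation with 12 gives the acetoxy sulfide F8, so no strong base is used once the acetate is in place. Oxidation with mCPBA (1 equiv, CH2Cl2, −78 °C) gives the sulfoxide F9, whose thermal syn elimination (toluene, CaCO3, 100 °C) can only run towards C10 and comes back to the route at 15.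

## Further compounds

F1 | step 14 | 2-[(1S,2S,4S,5R)-5-(but-2-yn-1-yl)-2-(tert-butyldimethylsilyloxy)-4-methyl-6-oxocycloheptyl]propan-2-yl acetate | O=C1C[C@H](C(C)(C)OC(C)=O)[C@@H](O[Si](C)(C)C(C)(C)C)C[C@H](C)[C@H]1CC#CC
F2 | step 14 | 2-[(1S,2S,4S,5R)-2-(tert-butyldimethylsilyloxy)-4-methyl-6-oxo-5-(2-oxobutyl)cycloheptyl]propan-2-yl acetate | O=C1C[C@H](C(C)(C)OC(C)=O)[C@@H](O[Si](C)(C)C(C)(C)C)C[C@H](C)[C@H]1CC(=O)CC
F3 | step 18 | 11-acetoxyguai-4-ene-3,8-dione with the C1, C7 and C10 configurations of 27 | O=C1C[C@H](C)[C@H]2CC(=O)C(C)=C2C[C@@H]1C(C)(C)OC(C)=O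
F4 | step 18 | (1R,7S,8R,10S)-11-acetoxy-8-hydroxyguai-4-en-3-one | O[C@@H]1C[C@H](C)[C@H]2CC(=O)C(C)=C2C[C@@H]1C(C)(C)OC(C)=O
F5 | step 9 | (4S)-4-(tert-butyldimethylsilyloxy)-7-(phenylsulfanyl)cyclohept-2-en-1-one (epimers at the sulfur-bearing carbon) | O=C1C=C[C@@H](O[Si](C)(C)C(C)(C)C)CCC1Sc1ccccc1
F6 | step 9 | (3R,4S)-4-(tert-butyldimethylsilyloxy)-7-(phenylsulfanyl)-3-(prop-1-en-2-yl)cycloheptan-1-one | O=C1C[C@H](C(C)=C)[C@@H](O[Si](C)(C)C(C)(C)C)CCC1Sc1ccccc1
F7 | step 9 | (3S,4S)-4-(tert-butyldimethylsilyloxy)-3-(2-hydroxypropan-2-yl)-7-(phenylsulfanyl)cycloheptan-1-one | O=C1C[C@H](C(C)(C)O)[C@@H](O[Si](C)(C)C(C)(C)C)CCC1Sc1ccccc1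
F8 | step 9 | 2-[(1S,2S)-2-(tert-butyldimethylsilyloxy)-6-oxo-5-(phenylsulfanyl)cycloheptyl]propan-2-yl acetate | O=C1C[C@H](C(C)(C)OC(C)=O)[C@@H](O[Si](C)(C)C(C)(C)C)CCC1Sc1ccccc1
F9 | step 9 | 2-[(1S,2S)-2-(tert-butyldimethylsilyloxy)-6-oxo-5-(phenylsulfinyl)cycloheptyl]propan-2-yl acetate | O=C1C[C@H](C(C)(C)OC(C)=O)[C@@H](O[Si](C)(C)C(C)(C)C)CCC1S(=O)c1ccccc1
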